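**Retrosynthetic overview**
1. Labdane numbering is used (ring A: C1–C5 and C10; ring B: C5–C10). The plan rests on C5 and C10 being neighbouring ring-fusion carbons: C5 carries C4 (with the gem-dimethyl group) and C10 carries its methyl and C1, so both arms of ring A can be added in one operation across a C5=C10 enone whose carbonyl is C9.
2. Late disconnections: the C2 acetate (selective acetylation of the 2,3-cis-diol), C11–C12 (C11 sulfone anion plus the C5 allylic chloride acetate), C9–C11 (methylenation and hydroboration of the C9 ketone), and the C8 methyl with C7=C8 (from the C7 silyl ether by elimination, α-iodination and Stille coupling).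
3. Ring A is closed second, by ring-closing metathesis at C2=C3 between an allyl group on C10 and a 1,1-dimethylallyl group on C5; this alkene then carries the cis-diol.
4. Both arms come from one three-component step on ring B: conjugate addition of prenyltrimethylsilane through its CMe2 terminus to C5 of (S)-5-silyloxy-2-methylcyclohex-2-enone, then allylation of the C10 enolate so formed.
5. Ring B is present from the start in (S)-carvone, whose isopropenyl group is degraded to the C7 oxygen by ozonolysis and Criegee rearrangement.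

Key step: step 4

Remark: labdane numbering is used for every bicyclic intermediate. The conjugate addition is run with a silicon Lewis acid, because a trichlorotitanium enolate would not be alkylated by allyl bromide, whereas the silyl enol ether can be opened to the lithium enolate.

**Route**

Step 1
Reactants: 1 (S)-carvone
Product: 3 (S)-5-acetoxy-2-methylcyclohex-2-en-1-one, via methoxy hydroperoxide 2 (not isolated)
Conditions: O3, CH2Cl2/MeOH, −78 °C; then Ac2O, Et3N, DMAP (cat.), −78 → 23 °C
Reagents that add atoms: ozone, [O-][O+]=O; methanol, CO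
Why: Ozone cleaves the electron-rich isopropenyl alkene faster than the conjugated ring alkene, methanol traps the carbonyl oxide as 2, and acetylation of the hydroperoxide triggers the Criegee rearrangement, in which the ring carbon migrates to oxygen with retention so that the stereocenter is carried over unchanged (the acetyl carbons of 3 are the old isopropenyl carbon and its methyl, and its carbonyl oxygen is taken as that of methanol after loss of methyl acetate).

Step 2
Reactants: 3 (S)-5-acetoxy-2-methylcyclohex-2-en-1-one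
Product: 4 (S)-5-hydroxy-2-methylcyclohex-2-en-1-one
Conditions: K2CO3 (cat.), MeOH, 0 °C
Reagents that add atoms: none
Why: Base-catalysed transesterification removes the acetate, and the low temperature should keep the β-hydroxy ketone from dehydrating to the cross-conjugated dienone.

Step 3
Reactants: 4 (S)-5-hydroxy-2-methylcyclohex-2-en-1-one
Product: 5 (S)-5-(tert-butyldimethylsilyloxy)-2-methylcyclohex-2-en-1-one
Conditions: TBSCl, imidazole, DMF, 0 → 23 °C
Reagents that add atoms: tert-butyldimethylsilyl chloride, CC(C)(C)[Si](C)(C)Cl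
Why: Imidazole-promoted silylation of the secondary alcohol gives the ether that shields one enone face in step 4 and later serves as the leaving group for the C7=C8 alkene.

Step 4
Reactants: 5 (S)-5-(tert-butyldimethylsilyloxy)-2-methylcyclohex-2-en-1-one; 6 prenyltrimethylsilane; 7 allyl bromide
Product: 10 (2R,3R,5S)-2-allyl-5-(tert-butyldimethylsilyloxy)-2-methyl-3-(2-methylbut-3-en-2-yl)cyclohexan-1-one, via trimethylsilyl enol ether 8 (not isolated), via lithium enolate 9 (not isolated)
Conditions: 6 (1.5 equiv), Tf2NH (5 mol %, gives Me3SiNTf2 in the flask), CH2Cl2, −78 → −40 °C; Et3N, concentrate; MeLi, THF, 0 → 23 °C; then 7, HMPA, −78 → 0 °C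
Reagents that add atoms: none
Why: Me3SiNTf2 silylates the carbonyl oxygen of 5 and the γ-carbon (CMe2 terminus) of 6 attacks C5 of the resulting silyloxyallyl cation in an open transition state; transfer of Me3Si from the β-silyl cation to triflimide returns the catalyst and leaves the C9–C10 trimethylsilyl enol ether 8, so C4–C5 is formed with allylic transposition and the enolate regiochemistry is fixed. MeLi then cleaves the O–Si bond to the lithium enolate 9, which is C-allylated at C10 by 7 to form C1–C10; the closest known reactions are the Hosomi–Sakurai conjugate allylation and the alkylation of a regiodefined enolate released from a silyl enol ether. No ring is closed here, the two alkene arms being kept for the metathesis of step 5. C5 is set by axial attack on the half-chair of 5 anti to the C7 silyloxy group (3,5-trans), and C10 by attack of 7 on the enolate face opposite the bulky 1,1-dimethylallyl group on C5, which sits pseudoaxial to avoid allylic strain with the C10 methyl, so the two arms end trans as the trans-decalin requires. The step needs γ- over α-attack of the silane (inherent in the SE2′ pathway of allylsilanes), 1,4- over 1,2-addition (soft π-nucleophile on the silyl-activated enone) and C-allylation at C10 only, which is secured because the enolate arises regiospecifically from the conjugate addition and never toward C8, the carbon β to the silyl ether. A stoichiometric titanium Lewis acid is avoided because its enolate would not react with allyl bromide.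

Step 5
Reactants: 10 (2R,3R,5S)-2-allyl-5-(tert-butyldimethylsilyloxy)-2-methyl-3-(2-methylbut-3-en-2-yl)cyclohexan-1-one
Product: 11 7-(tert-butyldimethylsilyloxy)-4,4,10-trimethyl-trans-decal-2-en-9-one (5-H and 7-OTBS on the face opposite the 10-methyl)
Conditions: second-generation Grubbs catalyst (H2IMes)(PCy3)Cl2Ru=CHPh (5 mol %), CH2Cl2, 40 °C
Reagents that add atoms: none
Why: Ring-closing metathesis of the allyl and 1,1-dimethylallyl arms closes ring A as a cyclohexene at C2=C3, driven by loss of ethylene and helped by the gem-dimethyl group (Thorpe–Ingold effect), and the trans arrangement of the arms gives the trans-decalin directly.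

Step 6
Reactants: 11 7-(tert-butyldimethylsilyloxy)-4,4,10-trimethyl-trans-decal-2-en-9-one
Product: 12 7-(tert-butyldimethylsilyloxy)-2,3-dihydroxy-4,4,10-trimethyl-trans-decalin-9-one (2-OH equatorial, 3-OH axial, both on the face opposite the 10-methyl)
Conditions: OsO4 (cat.), NMO, acetone/H2O, 23 °C
Reagents that add atoms: osmium tetroxide, O=[Os](=O)(=O)=O (delivers both oxygens, reoxidised by NMO); N-methylmorpholine N-oxide, C[N+]1([O-])CCOCC1; water, O
Why: Catalytic OsO4/NMO syn-dihydroxylation should deliver both oxygens to the face of C2=C3 opposite the axial C10 and C4 methyl groups, which sets C2 and C3 as in the target, as expected for a Δ2-4,4-dimethyl trans-decalin.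

Step 7
Reactants: 12 7-(tert-butyldimethylsilyloxy)-2,3-dihydroxy-4,4,10-trimethyl-trans-decalin-9-one
Product: 13 7-(tert-butyldimethylsilyloxy)-2,3-(isopropylidenedioxy)-4,4,10-trimethyl-trans-decalin-9-one
Conditions: 2,2-dimethoxypropane, PPTS (cat.), CH2Cl2, 23 °C
Reagents that add atoms: 2,2-dimethoxypropane, COC(C)(C)OC
Why: Acid-catalysed transacetalisation ties the cis-diol up as an acetonide that withstands the bases, organometallics and reductants ahead, while PPTS is too mild to cleave the secondary TBS ether.

Step 8
Reactants: 13 7-(tert-butyldimethylsilyloxy)-2,3-(isopropylidenedioxy)-4,4,10-trimethyl-trans-decalin-9-one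
Product: 14 2,3-(isopropylidenedioxy)-4,4,10-trimethyl-trans-decal-7-en-9-one
Conditions: DBU, toluene, 80 °C
Reagents that add atoms: none
Why: E1cB elimination, in which DBU enolises C9 toward C8 (the only enolisable side) and the axial C7 silyloxy group, aligned with the enolate π system, leaves as silanolate to give the C7=C8 enone.

Step 9
Reactants: 14 2,3-(isopropylidenedioxy)-4,4,10-trimethyl-trans-decal-7-en-9-one
Product: 15 8-iodo-2,3-(isopropylidenedioxy)-4,4,10-trimethyl-trans-decal-7-en-9-one
Conditions: I2, pyridine/CH2Cl2, 0 → 23 °C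
Reagents that add atoms: iodine, II
Why: α-Iodination of the enone by the pyridine addition, enolate iodination and elimination sequence (Baylis–Hillman-type) places iodine on C8, the only α-vinylic position.

Step 10
Reactants: 15 8-iodo-2,3-(isopropylidenedioxy)-4,4,10-trimethyl-trans-decal-7-en-9-one
Product: 16 2,3-(isopropylidenedioxy)-4,4,8,10-tetramethyl-trans-decal-7-en-9-one
Conditions: Me4Sn, Pd2(dba)3 (5 mol %), AsPh3, CuI (10 mol %), NMP, 80 °C
Reagents that add atoms: tetramethylstannane, C[Sn](C)(C)C
Why: Stille cross-coupling of the α-iodoenone with Me4Sn installs the C8 methyl group under neutral conditions that can neither enolise nor deconjugate the enone.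

Step 11
Reactants: 16 2,3-(isopropylidenedioxy)-4,4,8,10-tetramethyl-trans-decal-7-en-9-one
Product: 17 2,3-(isopropylidenedioxy)-4,4,8,10-tetramethyl-9-methylene-trans-decal-7-ene
Conditions: Ph3PCH3Br, KOtBu, toluene, 90 °C
Reagents that add atoms: methyltriphenylphosphonium bromide, C[P+](c1ccccc1)(c1ccccc1)c1ccccc1.[Br-]
Why: Wittig methylenation with the ylide generated by KOtBu in hot toluene, conditions suited to hindered ketones, converts C9=O into the exocyclic C9=C11 alkene and gives the 7,9(11)-diene, whose s-trans geometry is fixed by the ring.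

Step 12
Reactants: 17 2,3-(isopropylidenedioxy)-4,4,8,10-tetramethyl-9-methylene-trans-decal-7-ene
Product: 19 [2,3-(isopropylidenedioxy)-4,4,8,10-tetramethyl-trans-decal-7-en-9-yl]methanol (CH2OH cis to the 10-methyl), via B-alkyl-9-BBN adduct 18 (not isolated)
Conditions: 9-BBN-H, THF, 0 → 23 °C; then NaOH, H2O2, 0 °C
Reagents that add atoms: hydrogen peroxide, OO (oxygen on C11); 9-BBN-H, B1C2CCCC1CCC2 (its boron and ring stay only in intermediate 18)
Why: Hydroboration–oxidation, in which 9-BBN attacks only the 1,1-disubstituted C9=C11 bond (boron to terminal C11, trisubstituted C7=C8 untouched) from the face opposite the adjacent axial C10 methyl, so hydrogen enters C9 anti to that methyl and the CH2OH group ends equatorial and cis to it, as in drimenol.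

Step 13
Reactants: 19 [2,3-(isopropylidenedioxy)-4,4,8,10-tetramethyl-trans-decal-7-en-9-yl]methanol
Product: 20 [2,3-(isopropylidenedioxy)-4,4,8,10-tetramethyl-trans-decal-7-en-9-yl]methyl phenyl sulfide
Conditions: PhSSPh, PBu3, pyridine, 50 °C
Reagents that add atoms: diphenyl disulfide, c1ccccc1SSc1ccccc1
Why: Mukaiyama–Hata-type thioetherification, in which the alkoxyphosphonium salt is displaced by thiophenolate in an SN2 reaction at primary C11 without ionisation, so homoallyl rearrangement is avoided.

Step 14
Reactants: 20 [2,3-(isopropylidenedioxy)-4,4,8,10-tetramethyl-trans-decal-7-en-9-yl]methyl phenyl sulfide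
Product: 21 [2,3-(isopropylidenedioxy)-4,4,8,10-tetramethyl-trans-decal-7-en-9-yl]methyl phenyl sulfone
Conditions: (NH4)6Mo7O24·4H2O (cat.), 30% H2O2, EtOH, 0 → 23 °C
Reagents that add atoms: hydrogen peroxide, OO
Why: Molybdate-catalysed peroxide oxidation is chemoselective for sulfur over the trisubstituted C7=C8 alkene and takes the sulfide to the sulfone.

Step 15
Reactants: 21 [2,3-(isopropylidenedioxy)-4,4,8,10-tetramethyl-trans-decal-7-en-9-yl]methyl phenyl sulfone; 22 (E)-4-chloro-3-methylbut-2-en-1-yl acetate
Product: 24 11-(phenylsulfonyl)-2,3-(isopropylidenedioxy)labda-7,13E-dien-15-yl acetate (C11 epimers), via C11-lithiated sulfone 23 (not isolated)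
Conditions: n-BuLi, THF/HMPA, −78 °C; then 22, −78 → −20 °C
Reagents that add atoms: none
Why: Sulfone α-alkylation, in which the soft C11 carbanion displaces the primary allylic chloride of 22 in an SN2 reaction faster than it attacks the acetate carbonyl, forming C11–C12 with the E geometry of 22 retained, while the new C11 stereocenter is removed in step 16.

Step 16
Reactants: 24 11-(phenylsulfonyl)-2,3-(isopropylidenedioxy)labda-7,13E-dien-15-yl acetate
Product: 25 2,3-(isopropylidenedioxy)labda-7,13E-dien-15-yl acetate
Conditions: 6% Na(Hg), Na2HPO4, THF/MeOH, −20 °C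
Reagents that add atoms: none
Why: Reductive desulfonylation by electron transfer from sodium amalgam cleaves the C11–S bond and the buffered medium protonates C11, sparing the isolated alkenes, the acetonide and, at low temperature, the allylic acetate (any C15 alcohol formed would be re-acetylated in step 18).

Step 17
Reactants: 25 2,3-(isopropylidenedioxy)labda-7,13E-dien-15-yl acetate
Product: 26 (2S,3R,5S,9R,10S)-2,3-dihydroxylabda-7,13E-dien-15-yl acetate
Conditions: AcOH/H2O 4:1, 45 °C
Reagents that add atoms: none
Why: Acid-catalysed acetal hydrolysis in aqueous acetic acid frees the 2,3-diol without touching the primary allylic acetate or the trisubstituted alkenes.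

Step 18
Reactants: 26 (2S,3R,5S,9R,10S)-2,3-dihydroxylabda-7,13E-dien-15-yl acetate
Product: 27 (2S,3R,5S,9R,10S)-2-acetoxy-3-hydroxylabda-7,13E-dien-15-yl acetate (target CNP0254679.1)
Conditions: Ac2O (1.2 equiv), pyridine, CH2Cl2, 0 °C
Reagents that add atoms: acetic anhydride, CC(=O)OC(C)=O
Why: Selective acylation, in which the equatorial C2 hydroxyl reacts much faster than the axial C3 hydroxyl, which is neopentyl (next to the C4 gem-dimethyl group) and 1,3-diaxial to the C1 and C5 hydrogens, so the 2-monoacetate should result.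

**Compound list**
1 | (S)-carvone | O=C1C[C@@H](C(C)=C)CC=C1C | starting material
2 | (S)-5-(1-hydroperoxy-1-methoxyethyl)-2-methylcyclohex-2-en-1-one (not isolated) | O=C1C[C@@H](C(C)(OC)OO)CC=C1C | intermediate
3 | (S)-5-acetoxy-2-methylcyclohex-2-en-1-one | O=C1C[C@@H](OC(C)=O)CC=C1C | intermediate
4 | (S)-5-hydroxy-2-methylcyclohex-2-en-1-one | O=C1C[C@@H](O)CC=C1C | intermediate
5 | (S)-5-(tert-butyldimethylsilyloxy)-2-methylcyclohex-2-en-1-one | O=C1C[C@@H](O[Si](C)(C)C(C)(C)C)CC=C1C | intermediate
6 | prenyltrimethylsilane | CC(C)=CC[Si](C)(C)C | starting material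
7 | allyl bromide | C=CCBr | starting material
8 | 5-(tert-butyldimethylsilyloxy)-2-methyl-3-(2-methylbut-3-en-2-yl)-1-(trimethylsilyloxy)cyclohex-1-ene, 3,5-trans (not isolated) | C[Si](C)(C)OC1C[C@@H](O[Si](C)(C)C(C)(C)C)C[C@H](C(C)(C)C=C)C=1C | intermediate
9 | lithium enolate corresponding to 8 (not isolated) | [Li]OC1C[C@@H](O[Si](C)(C)C(C)(C)C)C[C@H](C(C)(C)C=C)C=1C | intermediate
10 | (2R,3R,5S)-2-allyl-5-(tert-butyldimethylsilyloxy)-2-methyl-3-(2-methylbut-3-en-2-yl)cyclohexan-1-one | O=C1C[C@@H](O[Si](C)(C)C(C)(C)C)C[C@H](C(C)(C)C=C)[C@@]1(C)CC=C | intermediate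
11 | 7-(tert-butyldimethylsilyloxy)-4,4,10-trimethyl-trans-decal-2-en-9-one | O=C1C[C@@H](O[Si](C)(C)C(C)(C)C)C[C@@H]2C(C)(C)C=CC[C@@]12C | intermediate
12 | 7-(tert-butyldimethylsilyloxy)-2,3-dihydroxy-4,4,10-trimethyl-trans-decalin-9-one | O=C1C[C@@H](O[Si](C)(C)C(C)(C)C)C[C@@H]2C(C)(C)[C@@H](O)[C@@H](O)C[C@@]12C | intermediate
13 | 7-(tert-butyldimethylsilyloxy)-2,3-(isopropylidenedioxy)-4,4,10-trimethyl-trans-decalin-9-one | O=C1C[C@@H](O[Si](C)(C)C(C)(C)C)C[C@@H]2C(C)(C)[C@H]3OC(C)(C)O[C@H]3C[C@@]12C | intermediate
14 | 2,3-(isopropylidenedioxy)-4,4,10-trimethyl-trans-decal-7-en-9-one | O=C1C=CC[C@@H]2C(C)(C)[C@H]3OC(C)(C)O[C@H]3C[C@@]12C | intermediate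
15 | 8-iodo-2,3-(isopropylidenedioxy)-4,4,10-trimethyl-trans-decal-7-en-9-one | O=C1C(I)=CC[C@@H]2C(C)(C)[C@H]3OC(C)(C)O[C@H]3C[C@@]12C | intermediate
16 | 2,3-(isopropylidenedioxy)-4,4,8,10-tetramethyl-trans-decal-7-en-9-one | O=C1C(C)=CC[C@@H]2C(C)(C)[C@H]3OC(C)(C)O[C@H]3C[C@@]12C | intermediate
17 | 2,3-(isopropylidenedioxy)-4,4,8,10-tetramethyl-9-methylene-trans-decal-7-ene | C=C1C(C)=CC[C@@H]2C(C)(C)[C@H]3OC(C)(C)O[C@H]3C[C@@]12C | intermediate
18 | C11 9-BBN adduct of 17 (not isolated) | C(B4C5CCCC4CCC5)[C@@H]1C(C)=CC[C@@H]2C(C)(C)[C@H]3OC(C)(C)O[C@H]3C[C@@]12C | intermediate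
19 | [2,3-(isopropylidenedioxy)-4,4,8,10-tetramethyl-trans-decal-7-en-9-yl]methanol | OC[C@@H]1C(C)=CC[C@@H]2C(C)(C)[C@H]3OC(C)(C)O[C@H]3C[C@@]12C | intermediate
20 | C11 phenyl sulfide of 19 | c4ccccc4SC[C@@H]1C(C)=CC[C@@H]2C(C)(C)[C@H]3OC(C)(C)O[C@H]3C[C@@]12C | intermediate
21 | C11 phenyl sulfone | O=S(=O)(c4ccccc4)C[C@@H]1C(C)=CC[C@@H]2C(C)(C)[C@H]3OC(C)(C)O[C@H]3C[C@@]12C | intermediate
22 | (E)-4-chloro-3-methylbut-2-en-1-yl acetate | CC(=O)OC/C=C(\C)CCl | starting material
23 | C11-lithiated sulfone (not isolated) | [Li]C(S(=O)(=O)c4ccccc4)[C@@H]1C(C)=CC[C@@H]2C(C)(C)[C@H]3OC(C)(C)O[C@H]3C[C@@]12C | intermediate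
24 | 11-(phenylsulfonyl)-2,3-(isopropylidenedioxy)labda-7,13E-dien-15-yl acetate (C11 epimers) | CC(=O)OC/C=C(\C)CC(S(=O)(=O)c4ccccc4)[C@@H]1C(C)=CC[C@@H]2C(C)(C)[C@H]3OC(C)(C)O[C@H]3C[C@@]12C | intermediate
25 | 2,3-(isopropylidenedioxy)labda-7,13E-dien-15-yl acetate | CC(=O)OC/C=C(\C)CC[C@@H]1C(C)=CC[C@@H]2C(C)(C)[C@H]3OC(C)(C)O[C@H]3C[C@@]12C | intermediate
26 | (2S,3R,5S,9R,10S)-2,3-dihydroxylabda-7,13E-dien-15-yl acetate | CC(=O)OC/C=C(\C)CC[C@@H]1C(C)=CC[C@@H]2C(C)(C)[C@@H](O)[C@@H](O)C[C@@]12C | intermediate
27 | (2S,3R,5S,9R,10S)-2-acetoxy-3-hydroxylabda-7,13E-dien-15-yl acetate | CC(=O)OC/C=C(\C)CC[C@@H]1C(C)=CC[C@@H]2C(C)(C)[C@@H](O)[C@@H](OC(C)=O)C[C@@]12C | target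

**Count and risks**
Total steps: 18. Longest linear sequence: 18 steps, from (S)-carvone to the target; 6, 7 and 22 are purchased and enter in steps 4 and 15.

Steps most likely to fail:

1. Step 4. The silicon-catalysed conjugate addition may stall at the α-methyl enone or be accompanied by loss of the C7 silyl ether. The crowded tetrasubstituted enolate may also undergo O-allylation, or proton exchange with the product followed by β-elimination at C7. The fallback sets out from 5 and comes back at 14, making the two C–C bonds in separate operations and replacing steps 4–8. Stoichiometric TiCl4-mediated Sakurai addition of 6 to 5 (CH2Cl2, −78 °C) with aqueous quench gives the conjugate-addition ketone F1. DBU then eliminates silanol to give the enone F2, whose only α-hydrogen is at C10. Kinetic deprotonation with LDA (THF, −78 °C) and alkylation with 7, anti to the C5 substituent, gives the allyl enone F3. Ring-closing metathesis with the second-generation Grubbs catalyst gives the dienone F4. OsO4/NMO dihydroxylates the isolated C2=C3 bond in preference to the electron-poor enone alkene, giving the diol F5, and acetonide formation (2,2-dimethoxypropane, PPTS) gives 14.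

2. Step 15. The hindered, α-branched sulfonyl carbanion may react sluggishly at the allylic chloride, be acylated or quenched by the acetate, or attack with allylic transposition. The fallback sets out from 19 and comes back at 25, forming C12–C13 instead of C11–C12 and making steps 13–16 unnecessary. Dess–Martin oxidation of 19 gives the aldehyde F6, and Wittig methylenation at −78 → 0 °C gives the 9-vinyl compound F7. 9-BBN-H hydroborates the monosubstituted alkene to the borane F8. B-alkyl Suzuki–Miyaura coupling (Pd(dppf)Cl2, AsPh3, Cs2CO3, DMF/H2O) with (E)-3-iodobut-2-en-1-yl acetate F9, made from (E)-3-iodobut-2-en-1-ol and Ac2O, then gives 25 with retention of the E geometry.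

3. Step 11. Addition of the ylide to the C9 carbonyl, flanked by quaternary C10 and the substituted C8, may fail, with the basic ylide instead removing a γ-hydrogen at C6 and returning or deconjugating the enone. The fallback sets out from 16 and comes back at 17 by Peterson olefination. Me3SiCH2Li with CeCl3 (THF, −78 °C), a small and weakly basic nucleophile, adds to C9 to give the β-hydroxysilane F10, and KH in THF brings about syn-elimination of silanolate to give 17.

**Further compounds**
F1 | step 4 | 5-(tert-butyldimethylsilyloxy)-2-methyl-3-(2-methylbut-3-en-2-yl)cyclohexan-1-one (3-substituent trans to the silyloxy group, C2 epimers) | O=C1C[C@@H](O[Si](C)(C)C(C)(C)C)C[C@H](C(C)(C)C=C)C1C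
F2 | step 4 | 6-methyl-5-(2-methylbut-3-en-2-yl)cyclohex-2-en-1-one (C6 epimers) | O=C1C=CC[C@H](C(C)(C)C=C)C1C
F3 | step 4 | 6-allyl-6-methyl-5-(2-methylbut-3-en-2-yl)cyclohex-2-en-1-one (allyl trans to the C5 substituent) | O=C1C=CC[C@H](C(C)(C)C=C)[C@@]1(C)CC=C
F4 | step 4 | 4,4,10-trimethyl-trans-decala-2,7-dien-9-one | O=C1C=CC[C@@H]2C(C)(C)C=CC[C@@]12C
F5 | step 4 | 2,3-dihydroxy-4,4,10-trimethyl-trans-decal-7-en-9-one (diol on the face opposite the 10-methyl) | O=C1C=CC[C@@H]2C(C)(C)[C@@H](O)[C@@H](O)C[C@@]12C
F6 | step 15 | 2,3-(isopropylidenedioxy)-4,4,8,10-tetramethyl-trans-decal-7-ene-9-carbaldehyde | O=C[C@@H]1C(C)=CC[C@@H]2C(C)(C)[C@H]3OC(C)(C)O[C@H]3C[C@@]12C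
F7 | step 15 | 2,3-(isopropylidenedioxy)-4,4,8,10-tetramethyl-9-vinyl-trans-decal-7-ene | C=C[C@@H]1C(C)=CC[C@@H]2C(C)(C)[C@H]3OC(C)(C)O[C@H]3C[C@@]12C
F8 | step 15 | C12 9-BBN adduct of F7 | C(B4C5CCCC4CCC5)C[C@@H]1C(C)=CC[C@@H]2C(C)(C)[C@H]3OC(C)(C)O[C@H]3C[C@@]12C
F9 | step 15 | (E)-3-iodobut-2-en-1-yl acetate | CC(=O)OC/C=C(\C)I
F10 | step 11 | 2,3-(isopropylidenedioxy)-4,4,8,10-tetramethyl-9-(trimethylsilylmethyl)-trans-decal-7-en-9-ol | C[Si](C)(C)CC1(O)C(C)=CC[C@@H]2C(C)(C)[C@H]3OC(C)(C)O[C@H]3C[C@@]12C
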